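## Structural features

The target is a (3R)-isoflavan: benzene ring A (C4a, C5 to C8, C8a) is fused to dihydropyran ring C (O1, C2, C3, C4), and C3 carries benzene ring B through the C3–C1′ bond. Ring A has OMe on C5, OH on C7, CHO on C8 and O1 on C8a; the formyl carbon lies para to the methoxy group and between two oxygens, so ring A has a latent mirror plane through C5 and C8 that only ring C breaks. Ring B is a resorcinol whose O2′ and C3′ are tied into a 2,2-dimethyl-2H-pyran (ring D, O1″–C2″(CH3)2–C3″=C4″), while the 4′-OH is free. C3 is the only stereocentre: a benzylic CH between two methylene groups (C2 and C4), with no neighbouring stereocentre or polar group to relay asymmetry, and configurationally stable once made. Fragile groups are the salicylaldehyde unit (reducible, chelating), the cis-styrenic alkene of ring D (sensitive to acid and to hydrogenation) and the electron-rich phenols. The real difficulty is to create the isolated C3 centre together with the C3–C1′ bond while the aldehyde and the ring D alkene are present, and to place the CHO on C8 and not on C6. The key step exploits the fact that both heterocycles are benzopyrans: ring C, taken at the 2H-chromene oxidation level, has a C3=C4 alkene whose C3 is the atom that must receive ring B, and its allylic carbon C2 is a CH2, whereas the competing C3″=C4″ alkene of ring D sits next to the quaternary C2″.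

## Logic of the disconnections

Route in one sentence: an enantioselective palladium-catalysed reductive Heck hydroarylation adds aryl bromide 14 across the C3=C4 bond of 6. This sentence does not describe the isoflavone or auxiliary routes.

16 ⇒ 15. The two O–Si bonds (on O7 and O4′) are cut. Both phenols are masked so that the salicylaldehyde OH cannot chelate palladium and one fluoride treatment ends the synthesis. Nothing is gained in skeleton; the gain is a key step free of acidic OH groups. The demand is a deprotection that spares CHO, the ring D alkene and C3.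

15 ⇒ 6 + 14 (key disconnection). The C3–C1′ bond is cut, together with one C4–H bond. C3 of the saturated ring C is the β-carbon of the styrenic C3=C4 alkene of 6, the position to which an aryl-palladium species delivers its aryl group. The cut divides the molecule into two achiral, flat benzopyran halves of equal size and removes the only stereocentre. The forward step must place the aryl on C3 and not C4, on one face of the alkene, reduce the C4–Pd bond before it eliminates, and leave the ring D alkene, the aldehyde and the silyl ethers untouched.

6 ⇒ 5 ⇒ 4. The O7–Si bond is cut, then the C4–C4a bond of ring C. In 4 the ether oxygen has only one free ortho carbon (the other carries CHO), so ring C can close in one way only, and that way puts C4 next to C5-OMe. Ring C is reduced to a three-carbon O-substituent. The forward step must close 6-endo onto the alkyne terminus and tolerate the free OH and the aldehyde.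

4 ⇒ 2 + 3, and 2 ⇒ 1. The O1–C2 bond is cut, then the O–CH3 bond. In 2 the two OH groups are equivalent and the two ring CH are equivalent, so mono-alkylation gives one product; the CHO is thereby fixed on C8 without any regiochemical decision. This reaches commercial 1 and 3. The demands are mono- against bis-alkylation (2 to 4) and methylation of the para-OH only (1 to 2).

14 ⇒ 10 (through 11, 12 and 13). The C4″–C3′ bond is cut; the O–C2″ bond is broken and re-formed on the way. In 10 the only free ortho carbon of the ether is the one between the two oxygens, because bromine occupies the other; bromine is thus blocking group first and palladium handle later. Ring D is reduced to an ether substituent. The forward step must tolerate the aryl bromide and the silyl ether at 140 °C.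

10 ⇒ 8 + 9, and 8 ⇒ 7. The O2′–C2″ bond is cut, then the O4′–Si bond. This reaches commercial 7 and 9. The demand is to tell the two OH groups of 7 apart; the one para to bromine is unhindered and is silylated, the one next to bromine is kept for the ether.

## Other disconnections considered

Alternative 1: the first idea is to cut the C3–H and C4–H bonds, back to isoflav-3-ene A1 (reached by classical isoflavonoid chemistry). The forward key step would be an iridium–phosphine-oxazoline asymmetric hydrogenation of A1 to isoflavan A2. Hydrogenation cannot be run with the ring D alkene or the aldehyde in place, so both would have to be added after A2. Ring D then needs the 2′-OH and 4′-OH told apart. Formylation of ring A of A2 must choose C8 over C6, and both carbons are ortho to O7 and ortho/para to the other two oxygens, so there is no structural basis for selectivity. The chosen plan carries the aldehyde and ring D through the stereo-defining step and is about half as long.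

Alternative 2: cut C3–C4 by an oxazolidinone-auxiliary enolate alkylation of imide A3 with benzylic bromide A4 to give A5, followed by reductive removal of the auxiliary and Mitsunobu closure of O1–C2. The stereochemistry is reliable, but the auxiliary is stoichiometric. The hydride step forces the aldehyde to be masked (the dioxolane in A4). A4 is a benzylic bromide flanked by two oxygens, a class that ionises easily. Ring C closure costs two further steps after the stereocentre is made. The chosen key step is catalytic and works on a ring C that is already closed.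

Alternative 3: cut C3–C4 and O1–C2 together by a formal [4+2] annulation of the o-quinone methide released from A6 with the azolium enolate of acyl imidazole A7 under a chiral N-heterocyclic carbene, giving dihydrocoumarin A8. The step is convergent and sets C3, but in A8 the C3–H is both benzylic and α to a lactone carbonyl, so it is acidic under the fluoride and base that generate the quinone methide. The lactone must then be reduced to a diol and re-closed, again with the aldehyde masked. The chosen plan makes C3 at the final oxidation level, where it cannot epimerise.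

Key step: step 8

Assumption: the sense of induction of (R)-BINAP in step 8 cannot be assigned in advance; it is taken to give the 3R product, and (S)-BINAP is used instead if the opposite face is favoured.

## Steps

Step 1
Reactants: 1 2,4,6-trihydroxybenzaldehyde
Product: 2 2,6-dihydroxy-4-methoxybenzaldehyde
Conditions: Me2SO4 (1.0 equiv), K2CO3 (1.0 equiv), acetone, 0 °C to rt
Reagents that add atoms: dimethyl sulfate COS(=O)(=O)OC
Why: Williamson O-methylation under mono-deprotonation; the 4-OH is para to the formyl group, the most acidic and the only hydroxyl not hydrogen-bonded to C=O, so its phenoxide should form and react first, and the hard electrophile in acetone favours O- over C-methylation.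

Step 2
Reactants: 2 2,6-dihydroxy-4-methoxybenzaldehyde; 3 3-bromoprop-1-yne (propargyl bromide)
Product: 4 2-hydroxy-4-methoxy-6-(prop-2-yn-1-yloxy)benzaldehyde
Conditions: 3 (1.05 equiv), K2CO3 (1.1 equiv), DMF, 0 °C to rt
Reagents that add atoms: none
Why: Williamson etherification; the two OH groups of 2 are equivalent by symmetry, so the first alkylation has no regiochemical choice, and the remaining OH of 4 is held in a strong hydrogen bond to the aldehyde, which should slow a second alkylation.

Step 3
Reactants: 4 2-hydroxy-4-methoxy-6-(prop-2-yn-1-yloxy)benzaldehyde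
Product: 5 7-hydroxy-5-methoxy-2H-chromene-8-carbaldehyde
Conditions: Ph3PAuNTf2 (3 mol %), CH2Cl2, rt
Reagents that add atoms: none
Why: Gold-catalysed intramolecular alkyne hydroarylation (6-endo-dig): monovalent gold activates the terminal alkyne and the ring carbon ortho to the ether oxygen, which is also ortho to OMe and para to OH, attacks the alkyne terminus; the other ortho position carries CHO, so only one chromene can form.

Step 4
Reactants: 5 7-hydroxy-5-methoxy-2H-chromene-8-carbaldehyde
Product: 6 5-methoxy-7-[(triisopropylsilyl)oxy]-2H-chromene-8-carbaldehyde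
Conditions: TIPSOTf (1.2 equiv), 2,6-lutidine (1.5 equiv), CH2Cl2, 0 °C
Reagents that add atoms: triisopropylsilyl trifluoromethanesulfonate CC(C)[Si](OS(=O)(=O)C(F)(F)F)(C(C)C)C(C)C
Why: Silylation of the hydrogen-bonded phenol with a silyl triflate and a hindered base; the bulky silyl ether removes the chelating salicylaldehyde OH before the palladium step and should withstand amine formate at 70 °C.

Step 5
Reactants: 7 4-bromobenzene-1,3-diol (4-bromoresorcinol)
Product: 8 2-bromo-5-[(triisopropylsilyl)oxy]phenol
Conditions: TIPSCl (1.0 equiv), imidazole (2.0 equiv), CH2Cl2/DMF 10:1, −20 to 0 °C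
Reagents that add atoms: chlorotriisopropylsilane CC(C)[Si](Cl)(C(C)C)C(C)C
Why: Steric selection in phenol silylation: the bulky chlorosilane should react at the OH para to bromine because the OH flanked by bromine is shielded; one equivalent at low temperature limits bis-silylation.

Step 6
Reactants: 8 2-bromo-5-[(triisopropylsilyl)oxy]phenol; 9 3-chloro-3-methylbut-1-yne
Product: 10 {4-bromo-3-[(2-methylbut-3-yn-2-yl)oxy]phenoxy}tri(propan-2-yl)silane
Conditions: 9 (1.5 equiv), CuCl2·2H2O (1 mol %), DBU (1.6 equiv), MeCN, 0 °C to rt
Reagents that add atoms: none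
Why: Copper-catalysed propargylic etherification of a phenol with a tertiary propargylic chloride, the standard entry to aryl 1,1-dimethylpropargyl ethers; only one free OH is present.

Step 7
Reactants: 10 {4-bromo-3-[(2-methylbut-3-yn-2-yl)oxy]phenoxy}tri(propan-2-yl)silane
Product: 14 8-bromo-2,2-dimethyl-5-[(triisopropylsilyl)oxy]-2H-chromene, via allenyl dienone 11 (not isolated), via allenylphenol 12 (not isolated), via o-quinone methide 13 (not isolated)
Conditions: o-xylene, 140 °C, sealed tube under argon
Reagents that add atoms: none
Why: Aromatic propargyl Claisen cascade: the [3,3]-sigmatropic shift to the only free ortho carbon gives 11, enolisation gives 12, a 1,5-hydrogen shift gives 13 and oxa-6π electrocyclisation closes ring D; bromine blocks the other ortho carbon, so the pyran is fused at the carbon between the two oxygens.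

Step 8
Reactants: 6 5-methoxy-7-[(triisopropylsilyl)oxy]-2H-chromene-8-carbaldehyde; 14 8-bromo-2,2-dimethyl-5-[(triisopropylsilyl)oxy]-2H-chromene
Product: 15 (3R)-3-{2,2-dimethyl-5-[(triisopropylsilyl)oxy]-2H-chromen-8-yl}-5-methoxy-7-[(triisopropylsilyl)oxy]-3,4-dihydro-2H-chromene-8-carbaldehyde
Conditions: 14 (1.3 equiv), Pd2(dba)3 (2.5 mol %), (R)-BINAP (6 mol %), HCO2H (2.0 equiv, added slowly), i-Pr2NEt (3.0 equiv), DMF, 70 °C
Reagents that add atoms: none
Why: Proposed new method: zerovalent palladium–(R)-BINAP inserts into the C8″–Br bond of 14, bromide dissociation in DMF gives a cationic aryl-palladium species (divalent palladium) that binds the C3=C4 alkene of 6, and syn migratory insertion delivers the aryl group to C3 and palladium to benzylic C4. The C4–Pd intermediate has no syn β-hydrogen (C3–H is anti to palladium, C4a is aromatic), so it waits for formate, which exchanges onto palladium, loses CO2 and gives 15 by C–H reductive elimination. The closest known reaction types are the palladium oxyarylation and hydroarylation of 2H-chromenes, which show the same C3-aryl/C4-palladium regiochemistry in racemic form, and enantioselective reductive Heck reactions of aryl halides with chiral bisphosphines and formate on intramolecular and strained bicyclic alkenes; the enantioselective intermolecular variant on a 2H-chromene is the untested element. No ring is closed: the step forms the C3–C1′ and C4–H bonds on preformed rings C and D. The C3 stereocentre is set in the migratory insertion under catalyst control, the C2-symmetric bisphosphine distinguishing the two faces of the rigid cis-alkene (ring A on one side of the C3=C4 bond, O1–CH2 on the other), as in asymmetric Heck arylation of cyclic cis-alkenes. Regioselectivity (aryl to C3, not C4) follows from η3-benzyl stabilisation of palladium at C4 and from the peri C5-OMe, which hinders aryl delivery to C4. Chemoselectivity for the alkene of 6 over the ring D alkenes of 14 and 15 rests on the quaternary C2″ next to C3″ and the peri silyloxy group at C5″, which make insertion there neopentyl-like; aldehyde and silyl ethers should be inert to amine formate.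

Step 9
Reactants: 15 (3R)-3-{2,2-dimethyl-5-[(triisopropylsilyl)oxy]-2H-chromen-8-yl}-5-methoxy-7-[(triisopropylsilyl)oxy]-3,4-dihydro-2H-chromene-8-carbaldehyde
Product: 16 (3R)-7-hydroxy-3-(5-hydroxy-2,2-dimethyl-2H-chromen-8-yl)-5-methoxy-3,4-dihydro-2H-chromene-8-carbaldehyde (CNP0272344.1)
Conditions: TBAF (2.5 equiv), AcOH (2.5 equiv), THF, 0 °C
Reagents that add atoms: none
Why: Fluoride cleavage of both aryl silyl ethers, buffered with AcOH so that the phenoxides are protonated at once; the aldehyde, the ring D alkene and the non-epimerisable C3 centre should be untouched.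

## Compound list

1 | 2,4,6-trihydroxybenzaldehyde | O=Cc1c(O)cc(O)cc1O | starting material
2 | 2,6-dihydroxy-4-methoxybenzaldehyde | COc1cc(O)c(C=O)c(O)c1 | intermediate
3 | 3-bromoprop-1-yne (propargyl bromide) | C#CCBr | starting material
4 | 2-hydroxy-4-methoxy-6-(prop-2-yn-1-yloxy)benzaldehyde | COc1cc(O)c(C=O)c(OCC#C)c1 | intermediate
5 | 7-hydroxy-5-methoxy-2H-chromene-8-carbaldehyde | COc1cc(O)c(C=O)c2OCC=Cc12 | intermediate
6 | 5-methoxy-7-[(triisopropylsilyl)oxy]-2H-chromene-8-carbaldehyde | COc1cc(O[Si](C(C)C)(C(C)C)C(C)C)c(C=O)c2OCC=Cc12 | intermediate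
7 | 4-bromobenzene-1,3-diol (4-bromoresorcinol) | Oc1ccc(Br)c(O)c1 | starting material
8 | 2-bromo-5-[(triisopropylsilyl)oxy]phenol | CC(C)[Si](C(C)C)(C(C)C)Oc1ccc(Br)c(O)c1 | intermediate
9 | 3-chloro-3-methylbut-1-yne | C#CC(C)(C)Cl | starting material
10 | {4-bromo-3-[(2-methylbut-3-yn-2-yl)oxy]phenoxy}tri(propan-2-yl)silane | C#CC(C)(C)Oc1cc(O[Si](C(C)C)(C(C)C)C(C)C)ccc1Br | intermediate
11 | 2-bromo-6-(3-methylbuta-1,2-dien-1-yl)-5-[(triisopropylsilyl)oxy]cyclohexa-2,4-dien-1-one (allenyl dienone, not isolated) | CC(C)=C=CC1C(=O)C(Br)=CC=C1O[Si](C(C)C)(C(C)C)C(C)C | intermediate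
12 | 6-bromo-2-(3-methylbuta-1,2-dien-1-yl)-3-[(triisopropylsilyl)oxy]phenol (allenylphenol, not isolated) | CC(C)=C=Cc1c(O)c(Br)ccc1O[Si](C(C)C)(C(C)C)C(C)C | intermediate
13 | 2-bromo-6-(3-methylbut-2-en-1-ylidene)-5-[(triisopropylsilyl)oxy]cyclohexa-2,4-dien-1-one (o-quinone methide, not isolated) | CC(C)=CC=C1C(=O)C(Br)=CC=C1O[Si](C(C)C)(C(C)C)C(C)C | intermediate
14 | 8-bromo-2,2-dimethyl-5-[(triisopropylsilyl)oxy]-2H-chromene | CC1(C)C=Cc2c(O[Si](C(C)C)(C(C)C)C(C)C)ccc(Br)c2O1 | intermediate
15 | (3R)-3-{2,2-dimethyl-5-[(triisopropylsilyl)oxy]-2H-chromen-8-yl}-5-methoxy-7-[(triisopropylsilyl)oxy]-3,4-dihydro-2H-chromene-8-carbaldehyde | COc1cc(O[Si](C(C)C)(C(C)C)C(C)C)c(C=O)c2c1C[C@H](c1ccc(O[Si](C(C)C)(C(C)C)C(C)C)c3c1OC(C)(C)C=C3)CO2 | intermediate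
16 | (3R)-7-hydroxy-3-(5-hydroxy-2,2-dimethyl-2H-chromen-8-yl)-5-methoxy-3,4-dihydro-2H-chromene-8-carbaldehyde | COc1cc(O)c(C=O)c2c1C[C@H](c1ccc(O)c3c1OC(C)(C)C=C3)CO2 | target

## Step count and least certain steps

Total: 9 steps. Longest linear sequence: 6 steps (1 → 2 → 4 → 5 → 6 → 15 → 16; steps 1 to 4, 8 and 9). The ring B branch (steps 5 to 7) joins at step 8.

Step 8 (key step, proposed new method). Four processes may fail:
- Face selection in the migratory insertion may be insufficient, since no chiral catalyst has been tuned for this alkene class.
- Formate may reduce the aryl-palladium bromide before it inserts into the 1,2-disubstituted alkene.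
- Palladium hydride may shift the C3=C4 alkene to the C2=C3 enol ether, which would lead to arylation at C2.
- The C4–Pd intermediate may ionise and eliminate towards C3, which erases the new centre.

Slow formate addition and the excess of 14 address the second and fourth. The fallback uses known chemistry and gives up catalyst control. It sets out from 6 and 14, which are coupled with an achiral catalyst (Pd(OAc)2, PPh3, HCO2Na, DMF, 80 °C), the reductive counterpart of the established palladium oxyarylation of 2H-chromenes. This gives racemic 3-{2,2-dimethyl-5-[(triisopropylsilyl)oxy]-2H-chromen-8-yl}-5-methoxy-7-[(triisopropylsilyl)oxy]-3,4-dihydro-2H-chromene-8-carbaldehyde F1. The enantiomers are separated by preparative supercritical-fluid chromatography on an amylose tris(3,5-dimethylphenylcarbamate) phase. The (3S)-enantiomer F2 is set aside and the (3R)-enantiomer is 15, where the route is rejoined.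

Step 1. Over-methylation and ring C-methylation of the phloroglucinol anion may compete with mono-O-methylation, because the mono-anion is ambident and 2 is still acidic. The fallback replaces selective alkylation by selective dealkylation. It sets out from 1, which is exhaustively O-methylated (Me2SO4 in excess, K2CO3, acetone, reflux) to 2,4,6-trimethoxybenzaldehyde F3. AlCl3 (3 equiv, CH2Cl2, rt) then cleaves only the two methyl ethers that can chelate aluminium with the formyl oxygen, and the route is rejoined at 2.

Step 3. Cationic gold may be sequestered as a gold acetylide by the terminal alkyne or by the salicylaldehyde unit, and the electron-rich chromene may oligomerise under the Lewis acid. The fallback changes both the order and the mechanism. It sets out from 4, which is silylated first (TIPSOTf, 2,6-lutidine, CH2Cl2) to 4-methoxy-2-(prop-2-yn-1-yloxy)-6-[(triisopropylsilyl)oxy]benzaldehyde F4. Heating in N,N-diethylaniline at 200 °C then builds the ring without metal, by [3,3] shift, hydrogen shift and oxa-6π closure (the O1–C2 bond is broken and re-formed). The route is rejoined at 6.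

Step 5. Silylation may occur at the more acidic OH next to bromine or at both OH groups, because acidity and steric access point in opposite directions. The fallback selects by leaving-group ability instead of by size. It sets out from 7, which is silylated twice (TIPSCl 2.5 equiv, imidazole, DMF) to [(4-bromo-1,3-phenylene)bis(oxy)]bis[tri(propan-2-yl)silane] F5. Cs2CO3 (0.5 equiv, DMF–H2O 10:1, rt) should then cleave the silyl ether next to bromine, whose phenoxide is the better leaving group, and the route is rejoined at 8.

## Further compounds

F1 | step 8 | racemic 3-{2,2-dimethyl-5-[(triisopropylsilyl)oxy]-2H-chromen-8-yl}-5-methoxy-7-[(triisopropylsilyl)oxy]-3,4-dihydro-2H-chromene-8-carbaldehyde | COc1cc(O[Si](C(C)C)(C(C)C)C(C)C)c(C=O)c2c1CC(c1ccc(O[Si](C(C)C)(C(C)C)C(C)C)c3c1OC(C)(C)C=C3)CO2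
F2 | step 8 | (3S)-3-{2,2-dimethyl-5-[(triisopropylsilyl)oxy]-2H-chromen-8-yl}-5-methoxy-7-[(triisopropylsilyl)oxy]-3,4-dihydro-2H-chromene-8-carbaldehyde | COc1cc(O[Si](C(C)C)(C(C)C)C(C)C)c(C=O)c2c1C[C@@H](c1ccc(O[Si](C(C)C)(C(C)C)C(C)C)c3c1OC(C)(C)C=C3)CO2
F3 | step 1 | 2,4,6-trimethoxybenzaldehyde | COc1cc(OC)c(C=O)c(OC)c1
F4 | step 3 | 4-methoxy-2-(prop-2-yn-1-yloxy)-6-[(triisopropylsilyl)oxy]benzaldehyde | COc1cc(O[Si](C(C)C)(C(C)C)C(C)C)c(C=O)c(OCC#C)c1
F5 | step 5 | [(4-bromo-1,3-phenylene)bis(oxy)]bis[tri(propan-2-yl)silane] | CC(C)[Si](C(C)C)(C(C)C)Oc1ccc(Br)c(O[Si](C(C)C)(C(C)C)C(C)C)c1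
A1 | alternative 1 | 3-[2,4-bis(methoxymethoxy)phenyl]-5-methoxy-7-(methoxymethoxy)-2H-chromene | COCOc1ccc(C2=Cc3c(OC)cc(OCOC)cc3OC2)c(OCOC)c1
A2 | alternative 1 | (3R)-3-[2,4-bis(methoxymethoxy)phenyl]-5-methoxy-7-(methoxymethoxy)-3,4-dihydro-2H-chromene | COCOc1ccc([C@H]2Cc3c(OC)cc(OCOC)cc3OC2)c(OCOC)c1
A3 | alternative 2 | (4R)-4-benzyl-3-({2,2-dimethyl-5-[(triisopropylsilyl)oxy]-2H-chromen-8-yl}acetyl)-1,3-oxazolidin-2-one | O=C(Cc1ccc(O[Si](C(C)C)(C(C)C)C(C)C)c2c1OC(C)(C)C=C2)N1[C@H](Cc2ccccc2)COC1=O
A4 | alternative 2 | 2-[3-(bromomethyl)-4-methoxy-2,6-bis(methoxymethoxy)phenyl]-1,3-dioxolane | COCOc1cc(OC)c(CBr)c(OCOC)c1C1OCCO1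
A5 | alternative 2 | (4R)-4-benzyl-3-[(2R)-2-{2,2-dimethyl-5-[(triisopropylsilyl)oxy]-2H-chromen-8-yl}-3-[3-(1,3-dioxolan-2-yl)-6-methoxy-2,4-bis(methoxymethoxy)phenyl]propanoyl]-1,3-oxazolidin-2-one | COCOc1cc(OC)c(C[C@H](c2ccc(O[Si](C(C)C)(C(C)C)C(C)C)c3c2OC(C)(C)C=C3)C(=O)N2[C@H](Cc3ccccc3)COC2=O)c(OCOC)c1C1OCCO1
A6 | alternative 3 | tert-butyl[2-(bromomethyl)-6-(1,3-dioxolan-2-yl)-3-methoxy-5-(methoxymethoxy)phenoxy]dimethylsilane | COCOc1cc(OC)c(CBr)c(O[Si](C)(C)C(C)(C)C)c1C1OCCO1
A7 | alternative 3 | 2-{2,2-dimethyl-5-[(triisopropylsilyl)oxy]-2H-chromen-8-yl}-1-(1H-imidazol-1-yl)ethan-1-one | O=C(Cc1ccc(O[Si](C(C)C)(C(C)C)C(C)C)c2c1OC(C)(C)C=C2)n1ccnc1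
A8 | alternative 3 | (3R)-3-{2,2-dimethyl-5-[(triisopropylsilyl)oxy]-2H-chromen-8-yl}-8-(1,3-dioxolan-2-yl)-5-methoxy-7-(methoxymethoxy)-3,4-dihydro-2H-chromen-2-one | COCOc1cc(OC)c2C[C@H](c3ccc(O[Si](C(C)C)(C(C)C)C(C)C)c4c3OC(C)(C)C=C4)C(=O)Oc2c1C1OCCO1
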